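In a one-step world, where the precatalyst charged works from the first minute and the rate follows the catalyst, the two factors are the charge ratios, 2 and 0.192. But in the spring run the target stood at 0.1% after 0.417 h and at 3.9% after 1.00 h, which I read as a catalyst waking during the run.

the same everywhere: starting material 26 mM; precatalyst 26 µM

| run | remark |
|---|---|
| spring | the very flask that is asked about, followed so far |
| flask |  |

spring run (percent of the starting material charged)

| time / h | target / % | starting material / % |
|---|---|---|
| 0.417 | 0.1 | 99.2 |
| 1.00 | 3.9 | 95.8 |
| 2.00 | 12.6 | 86.7 |
| 3.00 | 24.8 | 73.8 |
| 5.00 | 46.4 | 54.5 |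
| 6.00 | 51.5 | 47.2 |
| 8.00 | 63.2 | 38.0 |

(readings scatter by 0.5 percentage points)

1. factor on the rate of making target when 20% of the starting material are converted if precatalyst is charged twice over
2. factor on the rate when 20% of the starting material are converted if precatalyst is charged at 5.0 µM instead

So I counted the turnovers owed by each catalyst charged (a turnover number) when the conversion in question is reached:

turnovers needed = 20% × 26 mM / 26 µM = 200

With a double charge the count is 100, which the spring run reached near 10.0% conversion. I compared its rate there with its rate at 200, both read from the target readings:

factor ≈ 2 × 2.26 mM h⁻¹ / 3.17 mM h⁻¹ = 1.43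

At 5.0 µM the count is 1040, more than the 1000 that full conversion gives in the spring run, so that run holds no such point and one number was not enough. That flask has more turnovers to make, so in my own reckoning, which is not the forecast's, I expected a later arrival and put its factor above 0.192.

The forecast gave 1.6 (1.2 to 2.3) and 0.16 (0.08 to 0.27), noting: “Catalyst order itself is untested, so the ranges are wide”. Its second value differs from my reckoning, since it stands below the charge ratio of 0.192, while the high end of its range stands above it.

The simulation gave 1.51 and 0.329, the second above the forecast's high end.

    starting material + enzyme → target + enzyme, rate k1*[starting material]^2.5*[enzyme]/(1 + ([starting material]/Kh1)^2.5) (32.9 mM, k = 85600 M⁻²·⁵ min⁻¹)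
    precatalyst → enzyme (k = 0.00437 min⁻¹)

At the conversion asked about, the 5.0 µM flask held 17.5% of its catalyst as precatalyst, against 52.1% in the 26 µM flask at 2.51 h. With 0.26 h⁻¹, its 1040 turnovers took 6.64 h, an average of 157 h⁻¹ per catalyst charged, while the 200 turnovers of the 26 µM flask averaged 79.7 h⁻¹.

Readings and results were computed for an exercise; noise was put on by code.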